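A small charge of free catalyst invites a rule of thumb at the bench: at one concentration and one reagent charge, a larger loading reaches the same yield in proportionally less time.

| setting | Saturday's | Thursday's | Wednesday's | flask |
|---|---|---|---|---|
| starting material | 0.19 M | 0.19 M | 0.29 M | 0.19 M |
| reagent | 2 equiv | 2 equiv | 2 equiv | 2.00 equiv |
| free catalyst | 0.05 mol% | 0.075 mol% | 0.1 mol% | 0.1 mol% |
| remark | run made earlier | run made earlier | run made earlier |  |
| time |  |  |  | 10 h |

| run | time / h | product / % |
|---|---|---|
| Saturday's | 0.833 | 5 |
| Saturday's | 1.33 | 9 |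
| Saturday's | 2.00 | 14 |
| Saturday's | 3.00 | 19 |
| Saturday's | 4.00 | 23 |
| Saturday's | 6.00 | 36 |
| Saturday's | 10.0 | 45 |
| Thursday's | 1.33 | 15 |
| Thursday's | 3.00 | 26 |
| Thursday's | 4.00 | 33 |
| Thursday's | 6.00 | 41 |
| Thursday's | 8.00 | 48 |
| Thursday's | 10.0 | 54 |
| Wednesday's | 0.833 | 11 |
| Wednesday's | 2.50 | 33 |
| Wednesday's | 5.00 | 54 |
| Wednesday's | 8.00 | 66 |
| Wednesday's | 10.0 | 74 |

(scatter of a reading: 2 percentage points)

- the earlier runs were read with a standard deviation of 2 percentage points

- amount of product in percent of the starting material charged, at 2.0 h, 5.0 h and 10 h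

The flask at 5.0 h stands at 10.0 h, its elapsed time multiplied by its loading over Saturday's loading, the Saturday clock. You can test this clock on the readings: Thursday's run at 4.00 h reads 6.00 h on it and gave 33%, beside 36% for Saturday's run at 6.00 h, two readings that each scatter by 2 points. So I put the flask at 23% for 2.0 h, which is 4.00 h on the clock, and at 45% for 5.0 h.

The border comes at 10 h. The flask's clock then reads 20.0 h, twice Saturday's last reading and 1.33 times Thursday's last, so it lies later than the last reading of both runs at this concentration.

My own reckoning therefore goes round. On that estimate the flask's second 5.0 h starts with 55.0% of the starting material. Repeating the first lap, the pseudo-first-order view, gives 0.698 product. If one reagent goes per product, the reagent fraction is 0.775 at 5.0 h, and that first answer puts it at 0.651 at 10 h. Taking the rate as proportional to reagent, the second lap runs at 0.804 of the first, which gives 0.660. Another round gives 0.662, and that is the figure I commit to.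

The forecast gave 22%, 43% and 64%, holding “so the concentration dependence is weak”. My 0.662 at 10 h stands above its last figure.

The flask gives 23.9%, 44.7% and 64.5%.

    starting material + catalyst intermediate A ⇌ catalyst intermediate B (K = 3.00 M⁻¹, k = 2.60 M⁻¹ s⁻¹)
    reagent + free catalyst ⇌ catalyst intermediate A (K = 4.20 M⁻¹, k = 0.584 M⁻¹ s⁻¹)
    catalyst intermediate B ⇌ released group + catalyst intermediate C (K = 0.0610 M, k = 0.353 s⁻¹)
    catalyst intermediate C → free catalyst + product (k = 0.293 s⁻¹)

At 10 h the flask has 68% of its reagent left. At 10.0 h on the Saturday clock, the flask's 44.7% lies beside the 45% read in Saturday's run. Wednesday's run at 5.00 h reads 10.0 h, the same clock, at 1.53 times the flask's concentration, and it stood higher, at 54%.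

The runs were computed from invented constants, and the scatter is random.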